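**Strategy.** The 2-hydroxy-1,4-quinone ring is disconnected at C1–C8a and C2–C3 (and, in the same operation, C4–C4a). An aryne at C4a≡C8a of the benzo ring (ring B) inserts into the C(O)–CH2 bond of methyl acetoacetate; the resulting acetyl (C4a) and CH2CO2Me (C8a) arms close by Claisen condensation, and air oxidises C1. The step exploits the C5 oxygen of ring B: as a methyl ether next to C4a it polarises the aryne so that the enolate carbon bonds to C8a only, while its meta partner, a resorcinol-type oxygen on C8a, serves as the triflate leaving group. The precursor is a 3-methoxy-2-(trimethylsilyl)aryl triflate that already carries the aroyl and pyranonylmethyl groups.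

Key step: step 10

Remark: C1–C8a denote the naphthalene-1,4-dione numbering of the target; ring A is the 6-methylresorcinol-derived benzoyl ring and ring B the benzo ring of the quinone. The target is achiral and is treated as the drawn 2-hydroxyquinone/4-hydroxypyranone tautomer.

Step 1
Reactants: 1 2-(3,5-dihydroxyphenyl)acetic acid
Product: 2 benzyl 2-[3,5-bis(benzyloxy)phenyl]acetate
Conditions: BnBr, K2CO3, DMF, 60 °C
Reagents that add atoms: benzyl bromide BrCc1ccccc1
Why: Williamson O-alkylation (SN2) of both phenols and the carboxylate should give the tribenzyl compound, whose three benzyl groups are later removed together.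

Step 2
Reactants: 2 benzyl 2-[3,5-bis(benzyloxy)phenyl]acetate, 3 2,4-dimethoxy-6-methylbenzoic acid
Product: 5 benzyl 2-[3,5-bis(benzyloxy)-2-(2,4-dimethoxy-6-methylbenzoyl)phenyl]acetate, via mixed anhydride 4 (not isolated)
Conditions: TFAA, CH2Cl2, 0 → 23 °C
Reagents that add atoms: none
Why: Friedel–Crafts acylation, in which the mixed anhydride ionises to an acylium ion stabilised by its ortho- and para-methoxy groups and should attack C2 of the bis(benzyloxy)arene (para to one ether oxygen, ortho to the other, the two such positions being equivalent by symmetry) to give the tetra-ortho-substituted benzophenone.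

Step 3
Reactants: 5 benzyl 2-[3,5-bis(benzyloxy)-2-(2,4-dimethoxy-6-methylbenzoyl)phenyl]acetate
Product: 6 2-[2-(2,4-dimethoxy-6-methylbenzoyl)-3,5-dihydroxyphenyl]acetic acid
Conditions: H2 (1 atm), 10% Pd/C, EtOAc/MeOH, 23 °C
Reagents that add atoms: none
Why: Hydrogenolysis of the two benzyl ethers and the benzyl ester should leave the hindered diaryl ketone and the aryl methyl ethers of ring A untouched.

Step 4
Reactants: 6 2-[2-(2,4-dimethoxy-6-methylbenzoyl)-3,5-dihydroxyphenyl]acetic acid
Product: 7 2-[2-(2,4-dimethoxy-6-methylbenzoyl)-3,5-dihydroxy-4-iodophenyl]acetic acid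
Conditions: I2, NaHCO3, THF/H2O, 0 °C
Reagents that add atoms: iodine II
Why: Electrophilic aromatic iodination of the resorcinol anion should occur at the carbon between the two hydroxyl groups (the future C4a), the site favoured for 5-substituted resorcinols and 2,4-dihydroxyaryl ketones under iodine/bicarbonate and here also the less hindered one, while the anisole-type ring A does not react.

Step 5
Reactants: 7 2-[2-(2,4-dimethoxy-6-methylbenzoyl)-3,5-dihydroxy-4-iodophenyl]acetic acid
Product: 9 2-[2-(2,4-dimethoxy-6-methylbenzoyl)-3,5-dihydroxy-4-(trimethylsilyl)phenyl]acetic acid, via silyl ether 8 (not isolated)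
Conditions: HMDS, THF, 65 °C, then evaporation; n-BuLi (1.1 equiv), THF, −78 → 0 °C; aq. NH4Cl
Reagents that add atoms: hexamethyldisilazane C[Si](C)(C)N[Si](C)(C)C
Why: Iodine–lithium exchange on the per-silylated compound should outrun addition of n-BuLi to the silyl ester or to the tetra-ortho-substituted ketone, and the aryllithium is quenched at once by anionic 1,3-O→C silyl migration (retro-Brook rearrangement) from a flanking silyl ether, so that aqueous work-up should give the C-silylated resorcinol.

Step 6
Reactants: 9 2-[2-(2,4-dimethoxy-6-methylbenzoyl)-3,5-dihydroxy-4-(trimethylsilyl)phenyl]acetic acid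
Product: 10 2-[2-(2,4-dimethoxy-6-methylbenzoyl)-3-hydroxy-5-(trifluoromethanesulfonyloxy)-4-(trimethylsilyl)phenyl]acetic acid
Conditions: PhNTf2 (1.05 equiv), i-Pr2NEt, CH2Cl2, 0 °C
Reagents that add atoms: N-phenylbis(trifluoromethanesulfonimide) O=S(=O)(N(c1ccccc1)S(=O)(=O)C(F)(F)F)C(F)(F)F
Why: Selective O-sulfonylation, because the C8a hydroxyl (para to the ketone, free on one side) is more acidic and far more accessible than the C5 hydroxyl, which is hydrogen-bonded to the ketone and flanked by SiMe3 and the aroyl group.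

Step 7
Reactants: 10 2-[2-(2,4-dimethoxy-6-methylbenzoyl)-3-hydroxy-5-(trifluoromethanesulfonyloxy)-4-(trimethylsilyl)phenyl]acetic acid, 11 2,2,6-trimethyl-4H-1,3-dioxin-4-one
Product: 13 4-(2,4-dimethoxy-6-methylbenzoyl)-5-[3-(2,2-dimethyl-4-oxo-4H-1,3-dioxin-6-yl)-2-oxopropyl]-3-hydroxy-2-(trimethylsilyl)phenyl trifluoromethanesulfonate, via acyl imidazolide 12 (not isolated)
Conditions: CDI, THF, 23 °C; then addition to 11/LiN(SiMe3)2 (excess), THF, −78 °C; AcOH quench at −78 °C
Reagents that add atoms: none
Why: Crossed Claisen-type C-acylation, in which the acyl imidazolide should acylate the lithium dienolate of 11 at its γ-carbon while excess dienolate absorbs the phenol and product protons and the aryl triflate and aryl silane stay inert to lithium enolates at −78 °C.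

Step 8
Reactants: 13 4-(2,4-dimethoxy-6-methylbenzoyl)-5-[3-(2,2-dimethyl-4-oxo-4H-1,3-dioxin-6-yl)-2-oxopropyl]-3-hydroxy-2-(trimethylsilyl)phenyl trifluoromethanesulfonate
Product: 15 4-(2,4-dimethoxy-6-methylbenzoyl)-3-hydroxy-5-[(4-hydroxy-2-oxo-2H-pyran-6-yl)methyl]-2-(trimethylsilyl)phenyl trifluoromethanesulfonate, via acylketene 14 (not isolated)
Conditions: PhMe, 110 °C
Reagents that add atoms: none
Why: Thermal retro-[4+2] fragmentation of the dioxinone releases acetone and an acylketene, which should be trapped intramolecularly by the enol oxygen of the δ-ketone (lactonisation) to give the 4-hydroxy-2-pyranone.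

Step 9
Reactants: 15 4-(2,4-dimethoxy-6-methylbenzoyl)-3-hydroxy-5-[(4-hydroxy-2-oxo-2H-pyran-6-yl)methyl]-2-(trimethylsilyl)phenyl trifluoromethanesulfonate
Product: 16 4-(2,4-dimethoxy-6-methylbenzoyl)-3-methoxy-5-[(4-methoxy-2-oxo-2H-pyran-6-yl)methyl]-2-(trimethylsilyl)phenyl trifluoromethanesulfonate
Conditions: MeOH, PPh3, DIAD, THF, 0 → 23 °C
Reagents that add atoms: methanol CO
Why: Mitsunobu etherification should O-methylate both the acidic pyranone 4-OH (which reacts at O4) and the chelated C5 phenol under essentially neutral conditions, avoiding a free phenoxide next to the C–Si bond that could trigger premature silyl migration and loss of triflate.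

Step 10
Reactants: 16 4-(2,4-dimethoxy-6-methylbenzoyl)-3-methoxy-5-[(4-methoxy-2-oxo-2H-pyran-6-yl)methyl]-2-(trimethylsilyl)phenyl trifluoromethanesulfonate, 17 methyl 3-oxobutanoate
Product: 21 6-(2,4-dimethoxy-6-methylbenzoyl)-2-hydroxy-5-methoxy-7-[(4-methoxy-2-oxo-2H-pyran-6-yl)methyl]naphthalene-1,4-dione, via aryne 18 (not isolated), via keto ester 19 (not isolated), via naphthalenediol 20 (not isolated)
Conditions: 17 (2 equiv), CsF, MeCN, 80 °C; then NaOMe, MeOH, air, 23 °C; aq. HCl work-up
Reagents that add atoms: dioxygen O=O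
Why: Fluoride attacks silicon at C4a and triflate leaves from C8a to give aryne 18; the cesium enolate of 17 adds through carbon to C8a (bond C1–C8a), the aryl anion at C4a closes onto the ketone carbonyl (4-exo-trig) to a benzocyclobutenoxide, and this fragments, so that the aryne is formally inserted into the C(O)–CH2 bond and keto ester 19 carries acetyl on C4a and CH2CO2Me on C8a. NaOMe then triggers an intramolecular Claisen condensation of the acetyl enolate onto the ester (bond C3–C2, 6-exo-trig closure of the new carbocycle) to naphthalene-1,3-diol 20, whose anion is oxidised by air at C1 to the 2-hydroxy-1,4-quinone. The closest known reaction type is the one-pot aryne acyl-alkylation/condensation/aerobic oxidation of β-keto esters with 2-silylaryl triflates, which gives 2-hydroxy-1,4-naphthoquinones and has been run with 3-alkoxyarynes. No stereocentre is formed. The step needs attack at C8a and not C4a, which the C5 methoxy group secures: its inductive effect distorts the aryne so that nucleophiles add at the distal carbon and the aryl anion develops next to oxygen. It also needs the enolate to outcompete other aryne traps, which the excess of 17 and the hindered, non-enolisable benzophenone favour, and exchange of the pyranone methoxy group with methoxide is degenerate.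

Step 11
Reactants: 21 6-(2,4-dimethoxy-6-methylbenzoyl)-2-hydroxy-5-methoxy-7-[(4-methoxy-2-oxo-2H-pyran-6-yl)methyl]naphthalene-1,4-dione
Product: 22 6-(2,4-dihydroxy-6-methylbenzoyl)-2,5-dihydroxy-7-[(4-hydroxy-2-oxo-2H-pyran-6-yl)methyl]naphthalene-1,4-dione
Conditions: BBr3 (excess), CH2Cl2, −78 → 23 °C; then H2O
Reagents that add atoms: none
Why: Lewis-acid ether cleavage, in which BBr3 coordinates the ether and carbonyl oxygens (activating the chelated aryl ethers and the vinylogous methyl ester of the pyranone) and bromide removes each methyl group by SN2, so that hydrolysis should release the four remaining hydroxyl groups of the target.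

**Compound list**

1 | 2-(3,5-dihydroxyphenyl)acetic acid | OC(=O)Cc1cc(O)cc(O)c1 | starting material
2 | benzyl 2-[3,5-bis(benzyloxy)phenyl]acetate | O=C(Cc1cc(OCc2ccccc2)cc(OCc2ccccc2)c1)OCc1ccccc1 | intermediate
3 | 2,4-dimethoxy-6-methylbenzoic acid | COc1cc(C)c(C(=O)O)c(OC)c1 | starting material
4 | 2,4-dimethoxy-6-methylbenzoic trifluoroacetic anhydride | COc1cc(C)c(C(=O)OC(=O)C(F)(F)F)c(OC)c1 | intermediate (not isolated)
5 | benzyl 2-[3,5-bis(benzyloxy)-2-(2,4-dimethoxy-6-methylbenzoyl)phenyl]acetate | COc1cc(C)c(C(=O)c2c(CC(=O)OCc3ccccc3)cc(OCc3ccccc3)cc2OCc2ccccc2)c(OC)c1 | intermediate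
6 | 2-[2-(2,4-dimethoxy-6-methylbenzoyl)-3,5-dihydroxyphenyl]acetic acid | COc1cc(C)c(C(=O)c2c(CC(=O)O)cc(O)cc2O)c(OC)c1 | intermediate
7 | 2-[2-(2,4-dimethoxy-6-methylbenzoyl)-3,5-dihydroxy-4-iodophenyl]acetic acid | COc1cc(C)c(C(=O)c2c(CC(=O)O)cc(O)c(I)c2O)c(OC)c1 | intermediate
8 | trimethylsilyl 2-[2-(2,4-dimethoxy-6-methylbenzoyl)-4-iodo-3,5-bis(trimethylsilyloxy)phenyl]acetate | COc1cc(C)c(C(=O)c2c(CC(=O)O[Si](C)(C)C)cc(O[Si](C)(C)C)c(I)c2O[Si](C)(C)C)c(OC)c1 | intermediate (not isolated)
9 | 2-[2-(2,4-dimethoxy-6-methylbenzoyl)-3,5-dihydroxy-4-(trimethylsilyl)phenyl]acetic acid | COc1cc(C)c(C(=O)c2c(CC(=O)O)cc(O)c([Si](C)(C)C)c2O)c(OC)c1 | intermediate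
10 | 2-[2-(2,4-dimethoxy-6-methylbenzoyl)-3-hydroxy-5-(trifluoromethanesulfonyloxy)-4-(trimethylsilyl)phenyl]acetic acid | COc1cc(C)c(C(=O)c2c(CC(=O)O)cc(OS(=O)(=O)C(F)(F)F)c([Si](C)(C)C)c2O)c(OC)c1 | intermediate
11 | 2,2,6-trimethyl-4H-1,3-dioxin-4-one | CC1=CC(=O)OC(C)(C)O1 | starting material
12 | 4-(2,4-dimethoxy-6-methylbenzoyl)-3-hydroxy-5-[2-(imidazol-1-yl)-2-oxoethyl]-2-(trimethylsilyl)phenyl trifluoromethanesulfonate | COc1cc(C)c(C(=O)c2c(CC(=O)n3ccnc3)cc(OS(=O)(=O)C(F)(F)F)c([Si](C)(C)C)c2O)c(OC)c1 | intermediate (not isolated)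
13 | 4-(2,4-dimethoxy-6-methylbenzoyl)-5-[3-(2,2-dimethyl-4-oxo-4H-1,3-dioxin-6-yl)-2-oxopropyl]-3-hydroxy-2-(trimethylsilyl)phenyl trifluoromethanesulfonate | COc1cc(C)c(C(=O)c2c(CC(=O)CC3=CC(=O)OC(C)(C)O3)cc(OS(=O)(=O)C(F)(F)F)c([Si](C)(C)C)c2O)c(OC)c1 | intermediate
14 | 4-(2,4-dimethoxy-6-methylbenzoyl)-3-hydroxy-5-(2,4,6-trioxohex-5-en-1-yl)-2-(trimethylsilyl)phenyl trifluoromethanesulfonate (acylketene) | COc1cc(C)c(C(=O)c2c(CC(=O)CC(=O)C=C=O)cc(OS(=O)(=O)C(F)(F)F)c([Si](C)(C)C)c2O)c(OC)c1 | intermediate (not isolated)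
15 | 4-(2,4-dimethoxy-6-methylbenzoyl)-3-hydroxy-5-[(4-hydroxy-2-oxo-2H-pyran-6-yl)methyl]-2-(trimethylsilyl)phenyl trifluoromethanesulfonate | COc1cc(C)c(C(=O)c2c(Cc3cc(O)cc(=O)o3)cc(OS(=O)(=O)C(F)(F)F)c([Si](C)(C)C)c2O)c(OC)c1 | intermediate
16 | 4-(2,4-dimethoxy-6-methylbenzoyl)-3-methoxy-5-[(4-methoxy-2-oxo-2H-pyran-6-yl)methyl]-2-(trimethylsilyl)phenyl trifluoromethanesulfonate | COc1cc(C)c(C(=O)c2c(Cc3cc(OC)cc(=O)o3)cc(OS(=O)(=O)C(F)(F)F)c([Si](C)(C)C)c2OC)c(OC)c1 | intermediate
17 | methyl 3-oxobutanoate (methyl acetoacetate) | CC(=O)CC(=O)OC | starting material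
18 | 4-(2,4-dimethoxy-6-methylbenzoyl)-3-methoxy-5-[(4-methoxy-2-oxo-2H-pyran-6-yl)methyl]-1,2-didehydrobenzene (aryne) | COC1=C(C(=O)c2c(C)cc(OC)cc2OC)C(Cc2cc(OC)cc(=O)o2)=CC#C1 | intermediate (not isolated)
19 | methyl 2-{2-acetyl-4-(2,4-dimethoxy-6-methylbenzoyl)-3-methoxy-5-[(4-methoxy-2-oxo-2H-pyran-6-yl)methyl]phenyl}acetate | COC(=O)Cc1cc(Cc2cc(OC)cc(=O)o2)c(C(=O)c2c(C)cc(OC)cc2OC)c(OC)c1C(C)=O | intermediate (not isolated)
20 | 7-(2,4-dimethoxy-6-methylbenzoyl)-8-methoxy-6-[(4-methoxy-2-oxo-2H-pyran-6-yl)methyl]naphthalene-1,3-diol | COc1c(C(=O)c2c(C)cc(OC)cc2OC)c(Cc2cc(OC)cc(=O)o2)cc2cc(O)cc(O)c12 | intermediate (not isolated)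
21 | 6-(2,4-dimethoxy-6-methylbenzoyl)-2-hydroxy-5-methoxy-7-[(4-methoxy-2-oxo-2H-pyran-6-yl)methyl]naphthalene-1,4-dione | COc1cc(C)c(C(=O)c2c(Cc3cc(OC)cc(=O)o3)cc3c(c2OC)C(=O)C=C(O)C3=O)c(OC)c1 | intermediate
22 | 6-(2,4-dihydroxy-6-methylbenzoyl)-2,5-dihydroxy-7-[(4-hydroxy-2-oxo-2H-pyran-6-yl)methyl]naphthalene-1,4-dione | Cc1cc(O)cc(O)c1C(=O)c1c(Cc2cc(O)cc(=O)o2)cc2c(c1O)C(=O)C=C(O)C2=O | target

**Step count.** Total steps: 11. Longest linear sequence: 11 steps (1 → 22); compounds 3, 11 and 17 enter as purchased materials.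

**Steps most likely to fail**

Step 10 (aryne cascade). The aryne may be diverted, either by protonation of the aryl anion before it closes onto the ketone or by cycloaddition with the pyranone of a second molecule. The benzylic pyranone methylene may also be deprotonated and autoxidised during the aerobic base stage. The fallback sets out from 16 and uses the two handles one after the other, without an aryne. Negishi coupling of the aryl triflate with the Reformatsky reagent BrZnCH2CO2Me (Pd2(dba)3, XPhos, THF, 60 °C) should give methyl 2-{4-(2,4-dimethoxy-6-methylbenzoyl)-3-methoxy-5-[(4-methoxy-2-oxo-2H-pyran-6-yl)methyl]-2-(trimethylsilyl)phenyl}acetate F1. Friedel–Crafts ipso-acetyldesilylation of F1 (AcCl, AlCl3, CH2Cl2, −78 °C), which should be faster at the C–Si carbon than at any C–H of ring A, then places the acetyl group on C4a. The fallback comes back to the route at 19, here isolated. Ring closure is then done under argon with LiN(SiMe3)2 (THF, −78 → 0 °C) to give 20, which is oxidised separately with potassium nitrosodisulfonate, ON(SO3K)2, in buffered aqueous acetone to give 21.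

Step 5 (iodine–lithium exchange and silyl migration). Addition of n-BuLi to the silyl ester or the ketone, or proton transfer to the aryllithium, may compete with the exchange–migration sequence. The fallback sets out from 7 through its silyl ether 8 (made as in step 5) and replaces the organolithium by a palladium-catalysed silylation of the aryl iodide with hexamethyldisilane (Me3SiSiMe3, Pd(PPh3)4, xylene, 140 °C; oxidative addition, Si–Si transmetalation, C–Si reductive elimination). The same aqueous work-up removes the O-silyl groups, and the fallback comes back at 9 without any new compound.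

Step 11 (global demethylation). The long exposure to BBr3 needed for the ring A para ether and the pyranone ether may cause Lewis-acid-mediated condensation of the pyranone onto the diaryl ketone or general decomposition of the polyphenolic quinone. The fallback sets out from 21 and stages the deprotection. BCl3 (CH2Cl2, −78 → 0 °C) should remove only the two methyl ethers that can chelate boron (C5–OMe between the ketone and the quinone carbonyl, and the ring A ether ortho to the ketone), giving 2,5-dihydroxy-6-(2-hydroxy-4-methoxy-6-methylbenzoyl)-7-[(4-methoxy-2-oxo-2H-pyran-6-yl)methyl]naphthalene-1,4-dione F2. The two remaining ethers, both activated for SN2 dealkylation (the vinylogous ester of the pyranone and the anisole para to the ketone), are then cleaved by chloride (LiCl, DMF, 120 °C), and the fallback comes back at 22.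

**Further compounds**

F1 | step 10 | methyl 2-{4-(2,4-dimethoxy-6-methylbenzoyl)-3-methoxy-5-[(4-methoxy-2-oxo-2H-pyran-6-yl)methyl]-2-(trimethylsilyl)phenyl}acetate | COC(=O)Cc1cc(Cc2cc(OC)cc(=O)o2)c(C(=O)c2c(C)cc(OC)cc2OC)c(OC)c1[Si](C)(C)C
F0 | step 5 | none | none
F2 | step 11 | 2,5-dihydroxy-6-(2-hydroxy-4-methoxy-6-methylbenzoyl)-7-[(4-methoxy-2-oxo-2H-pyran-6-yl)methyl]naphthalene-1,4-dione | COc1cc(C)c(C(=O)c2c(Cc3cc(OC)cc(=O)o3)cc3c(c2O)C(=O)C=C(O)C3=O)c(O)c1
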